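Retrosynthetic cuts, in order: the methyl ester; the coumarin C4–C4a bond (pyranone ring opened to an aryl propiolate); the propiolate acyl–O and ArO–CH2 bonds (giving propiolic acid, resorcinol monobenzoate and a cyclohexenylmethanol); in the carbocycle C2–CH3, C1–CH2OH and C6–CH3 (giving a 3-substituted 5-isopropenylcyclohex-2-enone); finally isopropenyl is folded back into a cyclopropane and the chain is cut at CH2–CH2CO2Me, which leads to (+)-3-carene.
Enabling feature: in the 7-alkoxycoumarin, benzene carbon C4a lies para to the ether oxygen on C7 and ortho to ring oxygen O1. This is the most electron-rich and least crowded carbon of a resorcinol monoether. The O1–C2(=O)–C3=C4 part of the pyranone ring would not survive the Grignard, amide-base and methoxide steps used on the carbocycle, so it is built last.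
Forward order: the six-membered ring of carene becomes the carbocycle. The acid chain is grown on C10, C5 is oxidised and the three-membered ring is opened to isopropenyl. CH3, CH2OH and CH3 are then placed on the ring, the benzene ring is joined by Mitsunobu etherification, and the pyranone ring closes last, before ester hydrolysis.
Stereochemistry: C4 is C1 of (+)-3-carene. It directs the conjugate methyl addition to the opposite face, which sets C6 with the chain cis to isopropenyl. The resulting axial methyl directs formaldehyde to the other face, which sets C1 and gives the all-cis array of isopropenyl, CH2OAr and chain, (1R,4S,6R).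

Key step: step 16

Remark: carbocycle positions follow the name cyclohex-2-en-1-ylmethoxy (C1 CH–CH2O, C2 C–CH3, C3 =CH, C4 CH–isopropenyl, C5 CH2, C6 quaternary). Bicyclic compounds carry carane numbering (C1/C6 ring fusion, C7 CMe2, C10 the carbon on C3). Commercial (+)-3-carene is taken as enantiopure (1S,6R) material.

Step 1
Reactants: 1 (+)-3-carene
Product: 2 (1S,3S,4R,6R)-3,4-epoxycarane (oxygen anti to the CMe2 bridge)
Conditions: mCPBA, CH2Cl2, 0 °C
Reagents that add atoms: mCPBA (3-chloroperoxybenzoic acid), O=C(OO)c1cccc(Cl)c1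
Why: Prilezhaev epoxidation; the endo methyl of the cyclopropane shields one face of the only alkene, so oxygen should arrive anti to the three-membered ring (these two centres are erased again in steps 2 and 3).

Step 2
Reactants: 2 (1S,3S,4R,6R)-3,4-epoxycarane
Product: 3 (1S,4R,6R)-car-3(10)-en-4-ol (7,7-dimethyl-3-methylidenebicyclo[4.1.0]heptan-4-ol in carane numbering; OH anti to CMe2)
Conditions: LiN(i-Pr)2, Et2O, 0 °C → reflux; H2O work-up
Reagents that add atoms: none
Why: Base-induced isomerisation of an epoxide to an allylic alcohol (syn β-elimination); the amide bound to the epoxide oxygen should take the most accessible proton, that of the C10 methyl group, giving the exocyclic alkene and the secondary C4 alcohol.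

Step 3
Reactants: 3 (1S,4R,6R)-car-3(10)-en-4-ol
Product: 5 methyl 3-[(1S,6R)-7,7-dimethylbicyclo[4.1.0]hept-3-en-3-yl]propanoate, via ketene acetal 4 (not isolated)
Conditions: MeC(OMe)3 (excess), EtCO2H (cat.), xylene, 130 °C, MeOH distilled off
Reagents that add atoms: trimethyl orthoacetate, CC(OC)(OC)OC
Why: Johnson–Claisen rearrangement; ketene acetal 4 shifts [3,3] onto the exocyclic CH2, which extends C10 by CH2CO2Me to the complete three-carbon acid chain, returns the alkene to C3=C4 and creates no stereocentre.

Step 4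
Reactants: 5 methyl 3-[(1S,6R)-7,7-dimethylbicyclo[4.1.0]hept-3-en-3-yl]propanoate
Product: 6 methyl 3-[(1S,6R)-7,7-dimethyl-5-oxobicyclo[4.1.0]hept-3-en-3-yl]propanoate
Conditions: Rh2(cap)4 (1 mol %), t-BuOOH (70 % aq.), K2CO3 (0.5 equiv), CH2Cl2, rt
Reagents that add atoms: tert-butyl hydroperoxide, CC(C)(C)OO
Why: Allylic C–H oxidation by tert-butylperoxy radicals; as with 3-carene itself and 1-alkylcyclohexenes, attack at the ring CH2 next to the unsubstituted alkene carbon (C5) leads to the β,β-disubstituted enone, and ester and cyclopropane should be inert.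

Step 5
Reactants: 6 methyl 3-[(1S,6R)-7,7-dimethyl-5-oxobicyclo[4.1.0]hept-3-en-3-yl]propanoate
Product: 7 methyl 3-[(5S)-5-(2-chloropropan-2-yl)-3-oxocyclohex-1-en-1-yl]propanoate
Conditions: dry HCl, AcOH–CH2Cl2, 0 °C
Reagents that add atoms: hydrogen chloride, Cl
Why: Acid-induced homoconjugate opening of a cyclopropyl ketone; the protonated enone breaks the C6–C7 bond, which overlaps with the carbonyl π system and leads to a tertiary cation that chloride captures, while carane C1 (the later C4) is untouched.

Step 6
Reactants: 7 methyl 3-[(5S)-5-(2-chloropropan-2-yl)-3-oxocyclohex-1-en-1-yl]propanoate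
Product: 8 methyl 3-[(5S)-3-oxo-5-(prop-1-en-2-yl)cyclohex-1-en-1-yl]propanoate
Conditions: activated neutral Al2O3, hexane–Et2O, rt → 40 °C
Reagents that add atoms: none
Why: Dehydrochlorination on alumina, the way isopropenyl groups are released from terpenoid hydrochlorides; surface E2 elimination should prefer the six unhindered methyl hydrogens to the single ring methine hydrogen, and the absence of a soluble base disfavours enolate re-closure to the cyclopropane.

Step 7
Reactants: 8 methyl 3-[(5S)-3-oxo-5-(prop-1-en-2-yl)cyclohex-1-en-1-yl]propanoate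
Product: 9 methyl 3-[(1R,5S)-1-methyl-5-(prop-1-en-2-yl)-3-(trimethylsilyloxy)cyclohex-2-en-1-yl]propanoate
Conditions: MeMgBr, CuBr·SMe2 (10 mol %), Me3SiCl, DMPU, THF, −78 °C
Reagents that add atoms: methylmagnesium bromide, C[Mg]Br; chlorotrimethylsilane, C[Si](C)(C)Cl
Why: Copper-catalysed, chlorosilane-accelerated conjugate addition; methyl should add axially and anti to the equatorial isopropenyl group (the usual trans-3,5 outcome), setting C6 with the chain cis to isopropenyl, and immediate O-silylation stores the enolate regiochemistry and prevents Dieckmann-type attack on the ester.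

Step 8
Reactants: 9 methyl 3-[(1R,5S)-1-methyl-5-(prop-1-en-2-yl)-3-(trimethylsilyloxy)cyclohex-2-en-1-yl]propanoate
Product: 10 methyl 3-[(1R,2S,5S)-2-(hydroxymethyl)-1-methyl-3-oxo-5-(prop-1-en-2-yl)cyclohexyl]propanoate
Conditions: aq. HCHO (37 %), Yb(OTf)3 (10 mol %), THF, rt
Reagents that add atoms: formaldehyde, C=O
Why: Lanthanide-triflate-catalysed Mukaiyama aldol reaction with aqueous formaldehyde; the new C–C bond should form axially and anti to the pseudoaxial methyl of the neighbouring quaternary carbon, which places CH2OH cis to the chain and to isopropenyl (C1 of the target).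

Step 9
Reactants: 10 methyl 3-[(1R,2S,5S)-2-(hydroxymethyl)-1-methyl-3-oxo-5-(prop-1-en-2-yl)cyclohexyl]propanoate
Product: 11 methyl 3-[(1R,2S,5S)-2-{[tert-butyl(dimethyl)silyl]oxymethyl}-1-methyl-3-oxo-5-(prop-1-en-2-yl)cyclohexyl]propanoate
Conditions: TBSCl, imidazole, DMF, 0 °C → rt
Reagents that add atoms: tert-butyldimethylsilyl chloride, CC(C)(C)[Si](C)(C)Cl
Why: Standard silylation of a primary alcohol under weakly basic conditions, which should leave the epimerisable α-centre alone and blocks retro-aldol and β-elimination in the next step.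

Step 10
Reactants: 11 methyl 3-[(1R,2S,5S)-2-{[tert-butyl(dimethyl)silyl]oxymethyl}-1-methyl-3-oxo-5-(prop-1-en-2-yl)cyclohexyl]propanoate
Product: 13 methyl 3-[(1R,2S,5S)-2-{[tert-butyl(dimethyl)silyl]oxymethyl}-1-methyl-5-(prop-1-en-2-yl)-3-(trifluoromethylsulfonyloxy)cyclohex-3-en-1-yl]propanoate, via potassium enolate 12 (not isolated)
Conditions: KN(SiMe3)2, THF, −78 °C; then PhNTf2, −78 → 0 °C
Reagents that add atoms: N-phenylbis(trifluoromethanesulfonimide), O=S(=O)(N(c1ccccc1)S(=O)(=O)C(F)(F)F)C(F)(F)F
Why: Kinetic deprotonation at the unhindered CH2 (the α-methine next to the quaternary carbon offers only an equatorial, poorly aligned hydrogen) gives enolate 12, and O-sulfonylation fixes the position of the future C2=C3 double bond.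

Step 11
Reactants: 13 enol triflate of step 10
Product: 14 methyl 3-[(1R,2R,5S)-2-{[tert-butyl(dimethyl)silyl]oxymethyl}-1,3-dimethyl-5-(prop-1-en-2-yl)cyclohex-3-en-1-yl]propanoate
Conditions: MeMgBr, Fe(acac)3 (5 mol %), THF–NMP, −30 °C
Reagents that add atoms: methylmagnesium bromide, C[Mg]Br
Why: Iron-catalysed Kumada-type coupling of an alkenyl triflate with a methyl Grignard reagent, fast enough at low temperature to spare the methyl ester, the silyl ether and the two stereocentres flanking the new trisubstituted alkene.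

Step 12
Reactants: 14 silyl ether of step 11
Product: 15 methyl 3-[(1R,2R,5S)-2-(hydroxymethyl)-1,3-dimethyl-5-(prop-1-en-2-yl)cyclohex-3-en-1-yl]propanoate
Conditions: HF·pyridine, pyridine–THF, 0 °C → rt
Reagents that add atoms: none
Why: Fluoride cleavage of a primary silyl ether in a buffered medium, which avoids a free alkoxide and hence lactonisation onto the cis ester chain.

Step 13
Reactants: 15 methyl 3-[(1R,2R,5S)-2-(hydroxymethyl)-1,3-dimethyl-5-(prop-1-en-2-yl)cyclohex-3-en-1-yl]propanoate; 16 3-hydroxyphenyl benzoate (resorcinol monobenzoate)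
Product: 17 3-{[(1R,4S,6R)-6-(3-methoxy-3-oxopropyl)-2,6-dimethyl-4-(prop-1-en-2-yl)cyclohex-2-en-1-yl]methoxy}phenyl benzoate
Conditions: PPh3, DIAD, THF, 0 → 40 °C
Reagents that add atoms: none
Why: Mitsunobu etherification; the phenol, made more acidic by the benzoate, displaces the activated oxygen at the primary CH2, so no stereocentre is involved, and the benzoate guarantees mono-alkylation of resorcinol.

Step 14
Reactants: 17 aryl benzoate of step 13
Product: 18 methyl 3-[(1R,2R,5S)-2-[(3-hydroxyphenoxy)methyl]-1,3-dimethyl-5-(prop-1-en-2-yl)cyclohex-3-en-1-yl]propanoate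
Conditions: K2CO3 (0.2 equiv), MeOH, 0 °C → rt
Reagents that add atoms: none
Why: Transesterification; the aryl benzoate is far more electrophilic than the alkyl ester, and methoxide exchange at the methyl ester is degenerate.

Step 15
Reactants: 18 phenol of step 14; 19 propiolic acid
Product: 20 3-{[(1R,4S,6R)-6-(3-methoxy-3-oxopropyl)-2,6-dimethyl-4-(prop-1-en-2-yl)cyclohex-2-en-1-yl]methoxy}phenyl prop-2-ynoate
Conditions: DCC, DMAP (5 mol %), CH2Cl2, −20 → 0 °C
Reagents that add atoms: none
Why: Steglich esterification of the phenol; low temperature and little DMAP limit conjugate addition to the activated alkyne.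

Step 16
Reactants: 20 aryl propiolate of step 15
Product: 21 methyl 3-[(1R,2R,5S)-1,3-dimethyl-2-{[(2-oxo-2H-chromen-7-yl)oxy]methyl}-5-(prop-1-en-2-yl)cyclohex-3-en-1-yl]propanoate
Conditions: Ph3PAuNTf2 (5 mol %), ClCH2CH2Cl, 40 °C
Reagents that add atoms: none
Why: Cationic monovalent gold binds the terminal alkyne and makes its CH carbon electrophilic; the arene carbon ortho to the ester oxygen and para to the ether oxygen attacks it anti to gold in a Friedel–Crafts manner, and rearomatisation with protodeauration releases 21 and the catalyst. The closest known reaction type is the gold- or palladium-catalysed intramolecular hydroarylation of aryl alkynoates to coumarins. The pyranone ring closes in the 6-endo-dig mode with formation of the coumarin C4–C4a bond. No stereocentre is formed, and the three existing ones are remote from the reacting atoms. Site selectivity between the two positions ortho to the ester oxygen is needed: the one para to the alkoxy group is the more nucleophilic and is open, whereas the one between the two oxygens is flanked by the bulky branched ether, which should suppress the 5-alkoxy isomer. Chemoselectivity for the alkyne over the two isolated alkenes is also needed and rests on the preference of the π-acid for the alkyne, the proximity of the arene, and neutral, acid-free conditions that leave isopropenyl and ester alone.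

Step 17
Reactants: 21 coumarin methyl ester of step 16
Product: 23 3-[(1R,2R,5S)-1,3-dimethyl-2-{[(2-oxo-2H-chromen-7-yl)oxy]methyl}-5-(prop-1-en-2-yl)cyclohex-3-en-1-yl]propanoic acid (CNP0301632.1), via trilithium coumarinate 22 (not isolated)
Conditions: LiOH·H2O (4 equiv), THF–H2O, rt; then 1 M HCl to pH 2
Reagents that add atoms: lithium hydroxide, [Li+].[OH-]
Why: Saponification; hydroxide also opens the lactone to the (Z)-coumarinate 22, whose cis geometry makes re-lactonisation spontaneous on acidification, so that overall only the methyl ester is lost.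

Compound list
1 | (+)-3-carene, (1S,6R)-3,7,7-trimethylbicyclo[4.1.0]hept-3-ene | CC1=CC[C@@H]2[C@H](C1)C2(C)C | starting material
2 | (1S,3S,4R,6R)-3,4-epoxycarane, oxygen anti to CMe2 | C[C@]12C[C@H]3[C@H](C3(C)C)C[C@H]1O2 | intermediate
3 | (1S,4R,6R)-car-3(10)-en-4-ol, OH anti to CMe2 | C=C1C[C@H]2[C@H](C2(C)C)C[C@H]1O | intermediate
4 | 1-methoxyethenyl ether of 3 (ketene acetal) | C=C1C[C@H]2[C@H](C2(C)C)C[C@H]1OC(=C)OC | intermediate
5 | methyl 3-[(1S,6R)-7,7-dimethylbicyclo[4.1.0]hept-3-en-3-yl]propanoate | COC(=O)CCC1=CC[C@@H]2[C@H](C1)C2(C)C | intermediate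
6 | methyl 3-[(1S,6R)-7,7-dimethyl-5-oxobicyclo[4.1.0]hept-3-en-3-yl]propanoate | COC(=O)CCC1=CC(=O)[C@@H]2[C@H](C1)C2(C)C | intermediate
7 | methyl 3-[(5S)-5-(2-chloropropan-2-yl)-3-oxocyclohex-1-en-1-yl]propanoate | CC(C)(Cl)[C@@H]1CC(=O)C=C(CCC(=O)OC)C1 | intermediate
8 | methyl 3-[(5S)-3-oxo-5-(prop-1-en-2-yl)cyclohex-1-en-1-yl]propanoate | C=C(C)[C@@H]1CC(=O)C=C(CCC(=O)OC)C1 | intermediate
9 | methyl 3-[(1R,5S)-1-methyl-5-(prop-1-en-2-yl)-3-(trimethylsilyloxy)cyclohex-2-en-1-yl]propanoate | C=C(C)[C@@H]1CC(O[Si](C)(C)C)=C[C@](C)(CCC(=O)OC)C1 | intermediate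
10 | methyl 3-[(1R,2S,5S)-2-(hydroxymethyl)-1-methyl-3-oxo-5-(prop-1-en-2-yl)cyclohexyl]propanoate | C=C(C)[C@@H]1CC(=O)[C@H](CO)[C@](C)(CCC(=O)OC)C1 | intermediate
11 | tert-butyldimethylsilyl ether of 10, (1R,2S,5S) | C=C(C)[C@@H]1CC(=O)[C@H](CO[Si](C)(C)C(C)(C)C)[C@](C)(CCC(=O)OC)C1 | intermediate
12 | potassium enolate of 11 (double bond towards the CH2 next to the isopropenyl-bearing carbon) | C=C(C)[C@@H]1C=C([O-])[C@H](CO[Si](C)(C)C(C)(C)C)[C@](C)(CCC(=O)OC)C1.[K+] | intermediate
13 | enol triflate, (1R,2S,5S) | C=C(C)[C@@H]1C=C(OS(=O)(=O)C(F)(F)F)[C@H](CO[Si](C)(C)C(C)(C)C)[C@](C)(CCC(=O)OC)C1 | intermediate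
14 | methyl 3-[(1R,2R,5S)-2-{[tert-butyl(dimethyl)silyl]oxymethyl}-1,3-dimethyl-5-(prop-1-en-2-yl)cyclohex-3-en-1-yl]propanoate | C=C(C)[C@@H]1C=C(C)[C@H](CO[Si](C)(C)C(C)(C)C)[C@](C)(CCC(=O)OC)C1 | intermediate
15 | methyl 3-[(1R,2R,5S)-2-(hydroxymethyl)-1,3-dimethyl-5-(prop-1-en-2-yl)cyclohex-3-en-1-yl]propanoate | C=C(C)[C@@H]1C=C(C)[C@H](CO)[C@](C)(CCC(=O)OC)C1 | intermediate
16 | 3-hydroxyphenyl benzoate | O=C(Oc1cccc(O)c1)c1ccccc1 | starting material
17 | 3-{[(1R,4S,6R)-6-(3-methoxy-3-oxopropyl)-2,6-dimethyl-4-(prop-1-en-2-yl)cyclohex-2-en-1-yl]methoxy}phenyl benzoate | C=C(C)[C@@H]1C=C(C)[C@H](COc2cccc(OC(=O)c3ccccc3)c2)[C@](C)(CCC(=O)OC)C1 | intermediate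
18 | methyl 3-[(1R,2R,5S)-2-[(3-hydroxyphenoxy)methyl]-1,3-dimethyl-5-(prop-1-en-2-yl)cyclohex-3-en-1-yl]propanoate | C=C(C)[C@@H]1C=C(C)[C@H](COc2cccc(O)c2)[C@](C)(CCC(=O)OC)C1 | intermediate
19 | propiolic acid | C#CC(=O)O | starting material
20 | 3-{[(1R,4S,6R)-6-(3-methoxy-3-oxopropyl)-2,6-dimethyl-4-(prop-1-en-2-yl)cyclohex-2-en-1-yl]methoxy}phenyl prop-2-ynoate | C=C(C)[C@@H]1C=C(C)[C@H](COc2cccc(OC(=O)C#C)c2)[C@](C)(CCC(=O)OC)C1 | intermediate
21 | methyl ester of the target | C=C(C)[C@@H]1C=C(C)[C@H](COc2ccc3ccc(=O)oc3c2)[C@](C)(CCC(=O)OC)C1 | intermediate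
22 | trilithium salt of the ring-opened (Z)-coumarinate dicarboxylate | C=C(C)[C@@H]1C=C(C)[C@H](COc2ccc(/C=C\C(=O)[O-])c([O-])c2)[C@](C)(CCC(=O)[O-])C1.[Li+].[Li+].[Li+] | intermediate
23 | CNP0301632.1, (1R,4S,6R) in cyclohex-2-en-1-ylmethoxy numbering | C=C(C)[C@@H]1C=C(C)[C@H](COc2ccc3ccc(=O)oc3c2)[C@](C)(CCC(=O)O)C1 | target

Total step count: 17. Longest linear sequence: 17 steps (1 → 23); 16 and 19 are bought.

Steps most likely to fail

Step 6. Three things may go wrong. Hydrogen chloride may be lost towards the ring methine instead of a methyl group. The new double bond may drift on into conjugation. The α′-CH2 may enolise on basic sites of the support and re-close the three-membered ring. The fallback replaces the loss of HCl by a base-free thermal syn-elimination. It sets out from 7. Ionising substitution with PhSH and ZnI2 in CH2Cl2 gives methyl 3-{(5S)-3-oxo-5-[2-(phenylsulfanyl)propan-2-yl]cyclohex-1-en-1-yl}propanoate F1. One equivalent of mCPBA at −78 °C gives the corresponding sulfoxide F2. Heating F2 in toluene over CaCO3 expels the sulfenic acid through a five-membered transition state that strongly prefers methyl to methine hydrogens. The route is rejoined at 8.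

Step 8. Protodesilylation in the aqueous medium may outrun C–C bond formation, face selectivity may erode, and the axial hydroxymethyl ketone may epimerise or undergo retro-aldol cleavage before it is protected. The fallback changes the aldol reaction into an anhydrous α-alkoxymethylation. It sets out from 9. (tert-Butyldimethylsilyloxy)methyl chloride and catalytic ZnBr2 in CH2Cl2 at −20 °C transfer the already protected CH2O unit to the same enol ether carbon, from the same face. The route is rejoined at 11, and 10 and step 9 are skipped. No compound outside the list is made (entry F0).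

Step 4. Hydrogen abstraction may occur at the other ring CH2 or at the side-chain CH2, oxidation may run on to the enedione, and radical opening of the cyclopropane may lower the return. The fallback fixes the oxidation site through ionic steps. It sets out from 5.
- mCPBA gives methyl 3-[(1S,3S,4R,6R)-3,4-epoxy-7,7-dimethylbicyclo[4.1.0]heptan-3-yl]propanoate F3.
- PhSeSePh with NaBH4 in EtOH opens F3 at C4 to the hydroxy selenide methyl 3-[(1S,3S,4S,6R)-3-hydroxy-7,7-dimethyl-4-(phenylselanyl)bicyclo[4.1.0]heptan-3-yl]propanoate F4.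
- H2O2 gives its selenoxide F5, which eliminates away from the carbinol carbon to the tertiary allylic alcohol methyl 3-[(1S,3S,6R)-3-hydroxy-7,7-dimethylbicyclo[4.1.0]hept-4-en-3-yl]propanoate F6.
- Pyridinium chlorochromate in CH2Cl2 (Babler–Dauben oxidative transposition) moves oxygen to C5, and the route is rejoined at 6.

Further compounds
F1 | step 6 | methyl 3-{(5S)-3-oxo-5-[2-(phenylsulfanyl)propan-2-yl]cyclohex-1-en-1-yl}propanoate | CC(C)(Sc1ccccc1)[C@@H]1CC(=O)C=C(CCC(=O)OC)C1
F2 | step 6 | methyl 3-{(5S)-3-oxo-5-[2-(phenylsulfinyl)propan-2-yl]cyclohex-1-en-1-yl}propanoate (both configurations at sulfur) | CC(C)(S(=O)c1ccccc1)[C@@H]1CC(=O)C=C(CCC(=O)OC)C1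
F0 | step 8 | none | none
F3 | step 4 | methyl 3-[(1S,3S,4R,6R)-3,4-epoxy-7,7-dimethylbicyclo[4.1.0]heptan-3-yl]propanoate | COC(=O)CC[C@]12C[C@H]3[C@H](C3(C)C)C[C@H]1O2
F4 | step 4 | methyl 3-[(1S,3S,4S,6R)-3-hydroxy-7,7-dimethyl-4-(phenylselanyl)bicyclo[4.1.0]heptan-3-yl]propanoate | COC(=O)CC[C@]1(O)C[C@H]2[C@H](C2(C)C)C[C@@H]1[Se]c1ccccc1
F5 | step 4 | selenoxide of F4 (both configurations at selenium) | COC(=O)CC[C@]1(O)C[C@H]2[C@H](C2(C)C)C[C@@H]1[Se](=O)c1ccccc1
F6 | step 4 | methyl 3-[(1S,3S,6R)-3-hydroxy-7,7-dimethylbicyclo[4.1.0]hept-4-en-3-yl]propanoate | COC(=O)CC[C@]1(O)C[C@H]2[C@H](C2(C)C)C=C1
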